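**Plan**

- Retrosynthesis: cut the stearate O–acyl bond, then C1'–C2' of the decenyl chain (Grignard on a C5 carbaldehyde), then C1''=C2'' of the pentyl chain (Wittig on a C2 ester). The oxolane O1–C2 bond is then exchanged for an O1–C1'' acyl bond, which enlarges the ring to a 3,4-dihydroxyoxan-2-one; this comes from a 6-substituted 5,6-dihydropyran-2-one, and that from (R)-benzyl glycidyl ether and ethyl propiolate.
- Enabling feature: oxolane atoms O1, C2, C3(OH), C4H2, C5 plus pentyl C1'' form the skeleton of a 4-deoxy δ-lactone. C2/C3 carry vicinal oxygens (the cis-diol of an enoate), C4 is a bare methylene (no γ-hydroxyl, so no γ-lactone can form), and the lactone oxygen on C5 lies 1,4 to the α-carbon C2.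
- Forward: epoxide alkynylation; semihydrogenation/lactonisation (six-membered helper ring); cis-dihydroxylation; α-triflate/β-silyl ether; ring contraction to the oxolane (the only ring of the target); ester to pentyl; Grignard side chain; stearoylation; desilylation.
- Stereochemistry: C5 from the glycidyl ether. C3 and C2 by relay from C5: dihydroxylation anti to the lactone C6 substituent, then SN2 inversion at the α-carbon in the contraction, giving 2,3-cis-2,5-trans. C1' by chelation-controlled addition. Helpers: lactone carbonyl (kept as pentyl C1''), triflate, TBS, benzyl.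

Key step: step 5

Remark: carbon building blocks (ethyl propiolate, the phosphonium salt, 9-bromonon-1-ene, stearoyl chloride) are numbered as starting materials, and the organometallic species made from them in the flask as non-isolated intermediates.

**Step 1**
Reactants: 1 (R)-benzyl glycidyl ether; 2 ethyl propiolate
Product: 4 ethyl (5R)-6-(benzyloxy)-5-hydroxyhex-2-ynoate, via ethyl 3-lithiopropiolate 3 (not isolated)
Conditions: 2, n-BuLi, THF, −78 °C; BF3·OEt2; then 1, −78 °C; aq. NH4Cl
Reagents that add atoms: none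
Why: Yamaguchi–Hirao alkynylation, in which the BF3-activated terminal epoxide should be opened by the lithium acetylide at its unsubstituted carbon, so the existing stereocentre is untouched and stays R.

**Step 2**
Reactants: 4 ethyl (5R)-6-(benzyloxy)-5-hydroxyhex-2-ynoate
Product: 6 (6R)-6-[(benzyloxy)methyl]-5,6-dihydro-2H-pyran-2-one, via (Z)-hydroxy enoate 5 (not isolated)
Conditions: H2 (1 atm), Lindlar catalyst, quinoline, EtOAc, rt; then PPTS (cat.), toluene, 60 °C
Reagents that add atoms: none
Why: Lindlar semi-hydrogenation should give the Z-enoate, whose geometry brings the δ-hydroxyl onto the ester so that lactonisation (transesterification) closes the six-membered helper ring without touching the stereocentre.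

**Step 3**
Reactants: 6 (6R)-6-[(benzyloxy)methyl]-5,6-dihydro-2H-pyran-2-one
Product: 7 (3S,4S,6R)-6-[(benzyloxy)methyl]-3,4-dihydroxyoxan-2-one
Conditions: OsO4 (cat.), NMO, acetone–H2O, 0 °C → rt
Reagents that add atoms: osmium tetroxide (catalytic) O=[Os](=O)(=O)=O; N-methylmorpholine N-oxide C[N+]1([O-])CCOCC1; water O
Why: Upjohn dihydroxylation, in which OsO4 should add syn to the enoate face anti to the pseudo-equatorial C6 substituent of the half-chair lactone, setting C3 and C4 (both S) under substrate control, while the absence of an oxygen on C5 keeps the diol as the δ-lactone.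

**Step 4**
Reactants: 7 (3S,4S,6R)-6-[(benzyloxy)methyl]-3,4-dihydroxyoxan-2-one
Product: 9 (3S,4S,6R)-6-[(benzyloxy)methyl]-4-[(tert-butyldimethylsilyl)oxy]-2-oxooxan-3-yl trifluoromethanesulfonate, via hydroxy triflate 8 (not isolated)
Conditions: Tf2O (1.05 equiv), pyridine, CH2Cl2, −40 °C; then 2,6-lutidine, TBSOTf, −40 → 0 °C
Reagents that add atoms: trifluoromethanesulfonic anhydride O=S(=O)(OS(=O)(=O)C(F)(F)F)C(F)(F)F; tert-butyldimethylsilyl trifluoromethanesulfonate CC(C)(C)[Si](C)(C)OS(=O)(=O)C(F)(F)F
Why: Regioselective O-sulfonylation then O-silylation, in which the more acidic α-hydroxyl of the lactone should be triflated first (as in the selective 2-O-sulfonylation of aldonolactones) and the cis 4-hydroxyl, which cannot displace the triflate, is capped in the same flask; no stereocentre changes.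

**Step 5**
Reactants: 9 (3S,4S,6R)-6-[(benzyloxy)methyl]-4-[(tert-butyldimethylsilyl)oxy]-2-oxooxan-3-yl trifluoromethanesulfonate
Product: 11 methyl (2R,3S,5R)-5-[(benzyloxy)methyl]-3-[(tert-butyldimethylsilyl)oxy]oxolane-2-carboxylate, via open-chain hydroxy ester 10 (not isolated)
Conditions: K2CO3 (1.2 equiv), MeOH, −20 °C, short reaction time; pH 7 buffer
Reagents that add atoms: methanol CO
Why: Methoxide should add to the lactone carbonyl and open the six-membered ring by acyl–oxygen cleavage to methyl ester 10, whose C5 alkoxide then displaces the carbonyl-activated α-triflate by intramolecular SN2, so the ring oxygen moves from the carbonyl carbon to C2 and the carbonyl carbon leaves the ring as the exocyclic ester (oxan-2-one to oxolane, one atom fewer). The closest known reaction type is the base-induced ring contraction of α-triflyloxy δ-lactones to oxolane-2-carboxylates, well established for aldonolactone triflates. The oxolane closes in the 5-exo-tet mode, and no other ring can form because the only other oxygen is silylated. The one new stereocentre, C2, is set by stereospecific inversion of the (S)-triflate (itself fixed by the dihydroxylation anti to the C6 substituent), which places the ester cis to the silyloxy group and trans to the C5 substituent, the 2,3-cis-2,5-trans pattern of the target; C3 and C5 are untouched because the C5–O bond is never broken. The step needs substitution to outrun E2 loss of triflic acid and base epimerisation of the kinetic cis ester, which the weak base, the low temperature, the fast five-membered closure and a prompt buffered quench should secure.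

**Step 6**
Reactants: 11 methyl (2R,3S,5R)-5-[(benzyloxy)methyl]-3-[(tert-butyldimethylsilyl)oxy]oxolane-2-carboxylate; 12 butyltriphenylphosphonium bromide
Product: 15 {[(2S,3S,5R)-5-[(benzyloxy)methyl]-2-[(1Z)-pent-1-en-1-yl]oxolan-3-yl]oxy}(tert-butyl)dimethylsilane, via oxolane-2-carbaldehyde 13 (not isolated), via butylidenetriphenylphosphorane 14 (not isolated)
Conditions: DIBAL-H, CH2Cl2, −78 °C; then ylide from 12 and NaHMDS in THF, −78 → 0 °C; Rochelle salt work-up
Reagents that add atoms: none
Why: Partial DIBAL reduction of the α-alkoxy ester followed by Wittig olefination in the same flask should turn the extruded carbonyl carbon into C1'' of a pentenyl chain, the low temperature and the absence of isolation guarding the cis α-alkoxy aldehyde against epimerisation; no stereocentre is formed (the alkene is removed in step 7).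

**Step 7**
Reactants: 15 {[(2S,3S,5R)-5-[(benzyloxy)methyl]-2-[(1Z)-pent-1-en-1-yl]oxolan-3-yl]oxy}(tert-butyl)dimethylsilane
Product: 16 [(2R,4S,5S)-4-[(tert-butyldimethylsilyl)oxy]-5-pentyloxolan-2-yl]methanol
Conditions: H2 (1 atm), 10% Pd/C, EtOAc, rt
Reagents that add atoms: none
Why: Catalytic hydrogenation should saturate the alkene to the pentyl chain and hydrogenolyse the benzyl ether in one operation, the silyl ether being stable in ethyl acetate and no stereocentre being affected.

**Step 8**
Reactants: 16 [(2R,4S,5S)-4-[(tert-butyldimethylsilyl)oxy]-5-pentyloxolan-2-yl]methanol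
Product: 17 (2R,4S,5S)-4-[(tert-butyldimethylsilyl)oxy]-5-pentyloxolane-2-carbaldehyde
Conditions: Dess–Martin periodinane, NaHCO3, CH2Cl2, 0 °C → rt; used directly
Reagents that add atoms: none
Why: Dess–Martin oxidation should convert the primary alcohol to the aldehyde under buffered, non-epimerising conditions.

**Step 9**
Reactants: 17 (2R,4S,5S)-4-[(tert-butyldimethylsilyl)oxy]-5-pentyloxolane-2-carbaldehyde; 18 9-bromonon-1-ene
Product: 20 (1R)-1-[(2R,4S,5S)-4-[(tert-butyldimethylsilyl)oxy]-5-pentyloxolan-2-yl]dec-9-en-1-ol, via non-8-en-1-ylmagnesium bromide 19 (not isolated)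
Conditions: 18, Mg, Et2O, reflux; then 17, MgBr2·OEt2, CH2Cl2, −78 °C; aq. NH4Cl
Reagents that add atoms: none
Why: Chelation-controlled (Cram chelate) Grignard addition, in which magnesium should bridge the aldehyde and ring oxygens so that the nucleophile attacks from the side of the C2 hydrogen and gives the threo (1R) carbinol.

**Step 10**
Reactants: 20 (1R)-1-[(2R,4S,5S)-4-[(tert-butyldimethylsilyl)oxy]-5-pentyloxolan-2-yl]dec-9-en-1-ol; 21 octadecanoyl chloride
Product: 22 (1R)-1-[(2R,4S,5S)-4-[(tert-butyldimethylsilyl)oxy]-5-pentyloxolan-2-yl]dec-9-en-1-yl octadecanoate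
Conditions: pyridine, DMAP (cat.), CH2Cl2, 0 °C → rt
Reagents that add atoms: none
Why: DMAP-catalysed O-acylation of the only free hydroxyl should install the stearate with retention at C1', the ring hydroxyl being masked as its silyl ether.

**Step 11**
Reactants: 22 (1R)-1-[(2R,4S,5S)-4-[(tert-butyldimethylsilyl)oxy]-5-pentyloxolan-2-yl]dec-9-en-1-yl octadecanoate
Product: 23 (1R)-1-[(2R,4S,5S)-4-hydroxy-5-pentyloxolan-2-yl]dec-9-en-1-yl octadecanoate
Conditions: HF·pyridine, pyridine, THF, 0 °C → rt
Reagents that add atoms: none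
Why: Fluoride-mediated desilylation should free the ring hydroxyl without touching the ester or the alkene, the trans arrangement of acyloxy side chain and hydroxyl disfavouring acyl migration.

**Compound list**

1 | (R)-benzyl glycidyl ether | c1ccccc1COC[C@H]1CO1 | starting material
2 | ethyl propiolate | C#CC(=O)OCC | starting material
3 | ethyl 3-lithiopropiolate | [Li]C#CC(=O)OCC | intermediate
4 | ethyl (5R)-6-(benzyloxy)-5-hydroxyhex-2-ynoate | CCOC(=O)C#CC[C@@H](O)COCc1ccccc1 | intermediate
5 | ethyl (2Z,5R)-6-(benzyloxy)-5-hydroxyhex-2-enoate | CCOC(=O)/C=C\C[C@@H](O)COCc1ccccc1 | intermediate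
6 | (6R)-6-[(benzyloxy)methyl]-5,6-dihydro-2H-pyran-2-one | O=C1C=CC[C@H](COCc2ccccc2)O1 | intermediate
7 | (3S,4S,6R)-6-[(benzyloxy)methyl]-3,4-dihydroxyoxan-2-one | O=C1[C@@H](O)[C@@H](O)C[C@H](COCc2ccccc2)O1 | intermediate
8 | (3S,4S,6R)-6-[(benzyloxy)methyl]-4-hydroxy-2-oxooxan-3-yl trifluoromethanesulfonate | O=C1[C@@H](OS(=O)(=O)C(F)(F)F)[C@@H](O)C[C@H](COCc2ccccc2)O1 | intermediate
9 | (3S,4S,6R)-6-[(benzyloxy)methyl]-4-[(tert-butyldimethylsilyl)oxy]-2-oxooxan-3-yl trifluoromethanesulfonate | O=C1[C@@H](OS(=O)(=O)C(F)(F)F)[C@@H](O[Si](C)(C)C(C)(C)C)C[C@H](COCc2ccccc2)O1 | intermediate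
10 | methyl (2S,3S,5R)-6-(benzyloxy)-3-[(tert-butyldimethylsilyl)oxy]-5-hydroxy-2-[(trifluoromethanesulfonyl)oxy]hexanoate | COC(=O)[C@@H](OS(=O)(=O)C(F)(F)F)[C@@H](O[Si](C)(C)C(C)(C)C)C[C@@H](O)COCc1ccccc1 | intermediate
11 | methyl (2R,3S,5R)-5-[(benzyloxy)methyl]-3-[(tert-butyldimethylsilyl)oxy]oxolane-2-carboxylate | COC(=O)[C@H]1[C@@H](O[Si](C)(C)C(C)(C)C)C[C@H](COCc2ccccc2)O1 | intermediate
12 | butyltriphenylphosphonium bromide | CCCC[P+](c1ccccc1)(c1ccccc1)c1ccccc1.[Br-] | starting material
13 | (2R,3S,5R)-5-[(benzyloxy)methyl]-3-[(tert-butyldimethylsilyl)oxy]oxolane-2-carbaldehyde | O=C[C@H]1[C@@H](O[Si](C)(C)C(C)(C)C)C[C@H](COCc2ccccc2)O1 | intermediate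
14 | butylidenetriphenylphosphorane | CCCC=P(c1ccccc1)(c1ccccc1)c1ccccc1 | intermediate
15 | {[(2S,3S,5R)-5-[(benzyloxy)methyl]-2-[(1Z)-pent-1-en-1-yl]oxolan-3-yl]oxy}(tert-butyl)dimethylsilane | CCC/C=C\[C@H]1[C@@H](O[Si](C)(C)C(C)(C)C)C[C@H](COCc2ccccc2)O1 | intermediate
16 | [(2R,4S,5S)-4-[(tert-butyldimethylsilyl)oxy]-5-pentyloxolan-2-yl]methanol | CCCCC[C@H]1[C@@H](O[Si](C)(C)C(C)(C)C)C[C@H](CO)O1 | intermediate
17 | (2R,4S,5S)-4-[(tert-butyldimethylsilyl)oxy]-5-pentyloxolane-2-carbaldehyde | CCCCC[C@H]1[C@@H](O[Si](C)(C)C(C)(C)C)C[C@H](C=O)O1 | intermediate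
18 | 9-bromonon-1-ene | C=CCCCCCCCBr | starting material
19 | non-8-en-1-ylmagnesium bromide | C=CCCCCCCC[Mg]Br | intermediate
20 | (1R)-1-[(2R,4S,5S)-4-[(tert-butyldimethylsilyl)oxy]-5-pentyloxolan-2-yl]dec-9-en-1-ol | C=CCCCCCCC[C@@H](O)[C@H]1C[C@H](O[Si](C)(C)C(C)(C)C)[C@H](CCCCC)O1 | intermediate
21 | octadecanoyl chloride (stearoyl chloride) | CCCCCCCCCCCCCCCCCC(=O)Cl | starting material
22 | (1R)-1-[(2R,4S,5S)-4-[(tert-butyldimethylsilyl)oxy]-5-pentyloxolan-2-yl]dec-9-en-1-yl octadecanoate | C=CCCCCCCC[C@@H](OC(=O)CCCCCCCCCCCCCCCCC)[C@H]1C[C@H](O[Si](C)(C)C(C)(C)C)[C@H](CCCCC)O1 | intermediate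
23 | (1R)-1-[(2R,4S,5S)-4-hydroxy-5-pentyloxolan-2-yl]dec-9-en-1-yl octadecanoate | C=CCCCCCCC[C@@H](OC(=O)CCCCCCCCCCCCCCCCC)[C@H]1C[C@H](O)[C@H](CCCCC)O1 | target

**Step count and risks**

Total step count: 11. Longest linear sequence: 11 steps (from 1; the chain reagents 2, 12, 18 and 21 are commercial).

Steps most likely to fail:

Step 4. The two secondary hydroxyls may not be told apart well enough: triflation may also occur at O4 or at both oxygens. The fallback needs no discrimination. It sets out from diol 7, which is converted with SOCl2/Et3N into the cyclic sulfite of diol 7 F1 and oxidised (RuCl3 cat., NaIO4, MeCN–H2O) to the cyclic sulfate of diol 7 F2. K2CO3/MeOH should then open the lactone, and the freed alkoxide should attack the sulfate at the ester α-carbon (the position at which cyclic sulfates of 2,3-dihydroxy esters are opened) with inversion, giving the ring-contracted potassium oxolanyl sulfate F3. Hydrolysis (cat. H2SO4, THF–H2O) should give methyl (2R,3S,5R)-5-[(benzyloxy)methyl]-3-hydroxyoxolane-2-carboxylate F4, and silylation (TBSCl, imidazole, DMF) returns to the route at 11.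

Step 9. Facial selectivity may be poor if chelation of magnesium between the aldehyde and ring oxygens is incomplete. The fallback sets the carbinol centre by hydride reduction instead of C–C bond formation. It sets out from aldehyde 17; the Grignard adduct is carried on as the mixture of 20 and its epimer, the (1S)-carbinol F5, and oxidised (Dess–Martin periodinane) to the ketone 1-[(2R,4S,5S)-4-[(tert-butyldimethylsilyl)oxy]-5-pentyloxolan-2-yl]dec-9-en-1-one F6. Reduction with L-Selectride (THF, −78 °C) should follow the Felkin–Anh course for an α-oxygenated ketone and give the threo alcohol, returning to the route at 20.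

Step 6. The cis-configured α-alkoxy aldehyde may epimerise at C2 under the basic ylide, or the ester may be over-reduced. The fallback avoids the aldehyde. It sets out from ester 11, which is reduced (LiBH4, THF) to the primary alcohol [(2S,3S,5R)-5-[(benzyloxy)methyl]-3-[(tert-butyldimethylsilyl)oxy]oxolan-2-yl]methanol F7 and converted (Tf2O, 2,6-lutidine, CH2Cl2, −78 °C) to the corresponding primary triflate F8. Coupling with lithium dibutylcuprate (Et2O, −78 → −20 °C) should give the pentyl benzyl ether F9, and hydrogenolysis (H2, Pd/C, EtOAc) returns to the route at 16.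

**Further compounds**

F1 | step 4 | cyclic sulfite of diol 7, (3S,4S,6R)-6-[(benzyloxy)methyl]-3,4-(sulfinyldioxy)oxan-2-one | O=C1[C@H]2OS(=O)O[C@H]2C[C@H](COCc3ccccc3)O1
F2 | step 4 | cyclic sulfate of diol 7, (3S,4S,6R)-6-[(benzyloxy)methyl]-3,4-(sulfonyldioxy)oxan-2-one | O=C1[C@H]2OS(=O)(=O)O[C@H]2C[C@H](COCc3ccccc3)O1
F3 | step 4 | potassium (2R,3S,5R)-5-[(benzyloxy)methyl]-2-(methoxycarbonyl)oxolan-3-yl sulfate | COC(=O)[C@H]1[C@@H](OS(=O)(=O)[O-])C[C@H](COCc2ccccc2)O1.[K+]
F4 | step 4 | methyl (2R,3S,5R)-5-[(benzyloxy)methyl]-3-hydroxyoxolane-2-carboxylate | COC(=O)[C@H]1[C@@H](O)C[C@H](COCc2ccccc2)O1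
F5 | step 9 | (1S)-1-[(2R,4S,5S)-4-[(tert-butyldimethylsilyl)oxy]-5-pentyloxolan-2-yl]dec-9-en-1-ol | C=CCCCCCCC[C@H](O)[C@H]1C[C@H](O[Si](C)(C)C(C)(C)C)[C@H](CCCCC)O1
F6 | step 9 | 1-[(2R,4S,5S)-4-[(tert-butyldimethylsilyl)oxy]-5-pentyloxolan-2-yl]dec-9-en-1-one | C=CCCCCCCCC(=O)[C@H]1C[C@H](O[Si](C)(C)C(C)(C)C)[C@H](CCCCC)O1
F7 | step 6 | [(2S,3S,5R)-5-[(benzyloxy)methyl]-3-[(tert-butyldimethylsilyl)oxy]oxolan-2-yl]methanol | OC[C@H]1[C@@H](O[Si](C)(C)C(C)(C)C)C[C@H](COCc2ccccc2)O1
F8 | step 6 | [(2S,3S,5R)-5-[(benzyloxy)methyl]-3-[(tert-butyldimethylsilyl)oxy]oxolan-2-yl]methyl trifluoromethanesulfonate | FC(F)(F)S(=O)(=O)OC[C@H]1[C@@H](O[Si](C)(C)C(C)(C)C)C[C@H](COCc2ccccc2)O1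
F9 | step 6 | {[(2S,3S,5R)-5-[(benzyloxy)methyl]-2-pentyloxolan-3-yl]oxy}(tert-butyl)dimethylsilane | CCCCC[C@H]1[C@@H](O[Si](C)(C)C(C)(C)C)C[C@H](COCc2ccccc2)O1
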